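**Plan**
1. Ring numbering follows furan-2(5H)-one: O1, C2(=O), C3(CH3), C4(CO2H), C5(H, the stereocentre); the chain is C1'–C13'. Cuts, in order: C4-CO2H ⇐ tert-butyl ester; C5–C1' ⇐ racemic 5-bromobutenolide + terminal alkene; C5–Br ⇐ C5–H; C3=C4 and O1–C5 ⇐ phosphonopropanoic acid + tert-butyl bromopyruvate; C3'–C4' ⇐ allyl Grignard + C10 bromo alcohol.
2. Enabling feature: C5 lies between the acyloxy oxygen O1 and the C4=C3–C2=O enoate of the butenolide ring. Nickel can therefore abstract bromine from a C5–Br bond, leaving a planar, captodatively stabilised 2-oxofuranyl radical that has lost its configuration. The other radical terminus, C3, is blocked by the methyl group.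
3. Forward order: the butenolide ring is closed first by a tethered olefination and brominated at C5. It is then joined to tridec-12-enyl acetate by NiH hydroalkylation, and the acid is unmasked last.
4. Stereochemistry: the single (R) centre comes only from the chiral nickel catalyst, which funnels both enantiomers of the bromide into one product (enantioconvergent coupling).

Key step: step 6

Assumption: the absolute sense of induction of the Ni/bis(oxazoline) catalyst on this new electrophile cannot be derived safely from the acyclic cases. The ligand is defined as the enantiomer that gives the (R) product.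

**Step 1**
Reactants: 1 bromopyruvic acid (3-bromo-2-oxopropanoic acid)
Product: 2 tert-butyl 3-bromo-2-oxopropanoate
Conditions: Cl3CC(=NH)Ot-Bu (2 equiv), CH2Cl2/cyclohexane, rt
Reagents that add atoms: tert-butyl 2,2,2-trichloroacetimidate, CC(C)(C)OC(=N)C(Cl)(Cl)Cl
Why: O-tert-butylation of a carboxylic acid by the trichloroacetimidate is promoted by the substrate acid itself and needs no base, so the base-sensitive α-bromo-α-keto unit is not touched.

**Step 2**
Reactants: 2 tert-butyl 3-bromo-2-oxopropanoate; 3 2-(diethoxyphosphoryl)propanoic acid (racemic)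
Product: 5 tert-butyl 4-methyl-5-oxo-2,5-dihydrofuran-3-carboxylate, via acyloxy keto phosphonate 4 (not isolated)
Conditions: K2CO3 (2.2 equiv), MeCN, 0 °C to rt (3 and base first, then 2)
Reagents that add atoms: none
Why: Carboxylate SN2 on the α-bromo ketone followed by intramolecular Horner–Wadsworth–Emmons olefination of the very electrophilic α-keto ester carbonyl closes the five-membered ring, and the ester tether enforces the required geometry (C2 cis to C5, the two carboxyl carbons trans).

**Step 3**
Reactants: 5 tert-butyl 4-methyl-5-oxo-2,5-dihydrofuran-3-carboxylate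
Product: 6 rac-tert-butyl 2-bromo-4-methyl-5-oxo-2,5-dihydrofuran-3-carboxylate (the 5-bromobutenolide)
Conditions: NBS (1.05 equiv), AIBN (5 mol %), PhCF3, 80 °C
Reagents that add atoms: N-bromosuccinimide, O=C1CCC(=O)N1Br
Why: Wohl–Ziegler bromination, as practised on 3-methylfuran-2(5H)-one, should take the C5–H because that radical is both allylic and α-oxygenated while the C3 methyl offers only a primary allyl radical; the new centre is racemic, which is all the next step needs.

**Step 4**
Reactants: 7 10-bromodecan-1-ol
Product: 8 tridec-12-en-1-ol
Conditions: allylMgBr (2.5 equiv), Li2CuCl4 (3 mol %), THF, −20 °C to rt; aq NH4Cl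
Reagents that add atoms: allylmagnesium bromide, C=CC[Mg]Br
Why: Copper-catalysed Grignard–alkyl bromide cross-coupling (Kochi coupling) at a primary bromide, the first equivalent of Grignard reagent being consumed by the free hydroxyl group.

**Step 5**
Reactants: 8 tridec-12-en-1-ol
Product: 9 tridec-12-en-1-yl acetate
Conditions: Ac2O, pyridine, DMAP (cat.), CH2Cl2, rt
Reagents that add atoms: acetic anhydride, CC(=O)OC(C)=O
Why: Standard DMAP-catalysed acetylation of a primary alcohol, which installs the terminal acetate of the target before the union.

**Step 6**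
Reactants: 6 rac-tert-butyl 2-bromo-4-methyl-5-oxo-2,5-dihydrofuran-3-carboxylate; 9 tridec-12-en-1-yl acetate
Product: 10 tert-butyl (2R)-2-(13-acetoxytridecyl)-4-methyl-5-oxo-2,5-dihydrofuran-3-carboxylate
Conditions: NiBr2·diglyme (10 mol %), Ph-BOX [2,2'-(propane-2,2-diyl)bis(4-phenyl-4,5-dihydrooxazole), 12 mol %, the enantiomer that delivers 10], (EtO)3SiH, K3PO4·H2O, 2-MeTHF, 0 °C, slow addition of 6
Reagents that add atoms: none
Why: Proposed new method: a ligated Ni–H, formed from the nickel salt, the silane and the phosphate, adds anti-Markovnikov to the terminal alkene of 9 to give a primary alkylnickel, while a Ni(I) species abstracts bromine from either enantiomer of 6 to give the same planar C5 radical, which the chiral alkylnickel(II) captures before C(sp3)–C(sp3) reductive elimination from Ni(III). The closest known reaction types are the NiH/bis(oxazoline)-catalysed enantioconvergent hydroalkylation of terminal olefins with racemic acyclic 1-bromoalkyl esters and racemic α-bromo amides or lactams, and the enantioconvergent nickel-catalysed Negishi alkylation of racemic γ-chloro enoates; a cyclic 5-bromofuran-2(5H)-one, which is at once an α-acyloxy bromide and a vinylogous α-bromo ester, has not been used. No ring is closed. The C5 stereocentre is set by the ligand during radical capture and reductive elimination, and the C4 ester carbonyl can form a five-membered chelate (Ni–C5–C4–C=O) that takes over the directing role of the acyloxy carbonyl in the acyclic cases, a role the s-trans lactone carbonyl cannot play. The step needs C5 rather than C3 coupling of the ambident radical (C3 carries the methyl group, and bonding there would create a quaternary centre and break the conjugation), linear rather than branched alkylnickel (terminal alkene, primary Ni–C favoured), and Ni–H addition to the terminal alkene rather than to the shielded tetrasubstituted C3=C4 bond. Slow addition of 6 should keep the radical concentration low against C5–C5 dimerisation, and the weak heterogeneous base at 0 °C should leave the C5–H of 10 configurationally intact, just as equally hydrolysis-prone acyclic 1-bromoalkyl esters tolerate these conditions.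

**Step 7**
Reactants: 10 tert-butyl (2R)-2-(13-acetoxytridecyl)-4-methyl-5-oxo-2,5-dihydrofuran-3-carboxylate
Product: 11 (2R)-2-(13-acetoxytridecyl)-4-methyl-5-oxo-2,5-dihydrofuran-3-carboxylic acid (target)
Conditions: TFA/CH2Cl2 (1:4), 0 °C to rt
Reagents that add atoms: none
Why: Acidolysis of the tert-butyl ester through the tert-butyl cation leaves the primary acetate and the lactone intact and, since no base is present, cannot epimerise C5.

**Compound list**
1 | bromopyruvic acid (3-bromo-2-oxopropanoic acid) | O=C(O)C(=O)CBr | starting material
2 | tert-butyl 3-bromo-2-oxopropanoate | CC(C)(C)OC(=O)C(=O)CBr | intermediate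
3 | 2-(diethoxyphosphoryl)propanoic acid (racemic) | CCOP(=O)(OCC)C(C)C(=O)O | starting material
4 | tert-butyl 3-{[2-(diethoxyphosphoryl)propanoyl]oxy}-2-oxopropanoate (racemic, not isolated) | CCOP(=O)(OCC)C(C)C(=O)OCC(=O)C(=O)OC(C)(C)C | intermediate
5 | tert-butyl 4-methyl-5-oxo-2,5-dihydrofuran-3-carboxylate | CC1=C(C(=O)OC(C)(C)C)COC1=O | intermediate
6 | rac-tert-butyl 2-bromo-4-methyl-5-oxo-2,5-dihydrofuran-3-carboxylate | CC1=C(C(=O)OC(C)(C)C)C(Br)OC1=O | intermediate
7 | 10-bromodecan-1-ol | OCCCCCCCCCCBr | starting material
8 | tridec-12-en-1-ol | C=CCCCCCCCCCCCO | intermediate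
9 | tridec-12-en-1-yl acetate | C=CCCCCCCCCCCCOC(C)=O | intermediate
10 | tert-butyl (2R)-2-(13-acetoxytridecyl)-4-methyl-5-oxo-2,5-dihydrofuran-3-carboxylate | CC(=O)OCCCCCCCCCCCCC[C@H]1OC(=O)C(C)=C1C(=O)OC(C)(C)C | intermediate
11 | (2R)-2-(13-acetoxytridecyl)-4-methyl-5-oxo-2,5-dihydrofuran-3-carboxylic acid | CC(=O)OCCCCCCCCCCCCC[C@H]1OC(=O)C(C)=C1C(=O)O | target

Total step count: 7. Longest linear sequence: 5 (steps 1, 2, 3, 6, 7).

**Steps most likely to fail**

**1. Step 6.**
- What may go wrong: reductive debromination by the silane/base pair, dimerisation of the stabilised C5 radical, hydrolysis of the C–Br bond by the hydrated base, or poor enantiofacial discrimination.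
- The fallback uses known polar chemistry on the ring-opened aldehyde. It sets out from 6 and 9 and returns at 10.
- Bromide 6 would be hydrolysed (H2O/acetone, rt) to tert-butyl 2-hydroxy-4-methyl-5-oxo-2,5-dihydrofuran-3-carboxylate F1.
- The ring-opened carboxylate of F1 would be O-methylated (MeI, K2CO3, DMF) to the open normal ester 1-tert-butyl 4-methyl (2E)-2-formyl-3-methylbut-2-enedioate F2, in which CHO is cis to CO2Me.
- Alkene 9 would be hydroborated with Et2BH to 13-(diethylboranyl)tridecyl acetate F3. Boron–zinc exchange with Et2Zn would then give bis(13-acetoxytridecyl)zinc F4.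
- Catalytic asymmetric 1,2-addition of F4 to F2 would follow, using Ti(OiPr)4 and (1S,2S)-1,2-bis(trifluoromethanesulfonamido)cyclohexane in toluene at −20 °C. By analogy with aromatic and α,β-unsaturated aldehydes, this ligand antipode is expected to give the (R)-carbinol.
- The product would be 1-tert-butyl 4-methyl (2E)-2-[(1R)-14-acetoxy-1-hydroxytetradecyl]-3-methylbut-2-enedioate F5, which lactonises onto the cis methyl ester on mildly acidic work-up to give 10.

**2. Step 3.**
- What may go wrong: competing hydrogen abstraction at the C3 methyl group, over-bromination, or acid-induced loss of the tert-butyl group.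
- The fallback replaces the radical process by an ionic one. It sets out from 5 and returns at 6.
- Soft enolisation (TBSOTf, Et3N, CH2Cl2, 0 °C) would give tert-butyl 5-[(tert-butyldimethylsilyl)oxy]-4-methylfuran-3-carboxylate F6.
- The only free furan position of F6, the later C5, would then be brominated electrophilically with NBS in THF at −78 °C, with loss of the silyl group, to give 6.

**3. Step 2.**
- What may go wrong: base-induced self-condensation of the enolisable bromo keto ester before or after the alkylation, or deprotonation and decay of the product butenolide.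
- The fallback closes the ring without a basic olefination. It sets out from 2 and returns at 5.
- Compound 2 would be esterified with potassium 2-bromopropanoate (acetone, 0 °C) to tert-butyl 3-[(2-bromopropanoyl)oxy]-2-oxopropanoate F7.
- Cyclisation by an intramolecular Reformatsky reaction (activated Zn, THF) would give tert-butyl 3-hydroxy-4-methyl-5-oxooxolane-3-carboxylate F8.
- Dehydration with SOCl2/pyridine at 0 °C, through the chlorosulfite of the tertiary alcohol F9, would proceed towards the acidic C–H next to the lactone carbonyl and give 5.

**Further compounds**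
F1 | step 6 | tert-butyl 2-hydroxy-4-methyl-5-oxo-2,5-dihydrofuran-3-carboxylate (racemic) | CC1=C(C(=O)OC(C)(C)C)C(O)OC1=O
F2 | step 6 | 1-tert-butyl 4-methyl (2E)-2-formyl-3-methylbut-2-enedioate | COC(=O)/C(C)=C(\C=O)C(=O)OC(C)(C)C
F3 | step 6 | 13-(diethylboranyl)tridecyl acetate | CCB(CC)CCCCCCCCCCCCCOC(C)=O
F4 | step 6 | bis(13-acetoxytridecyl)zinc | CC(=O)OCCCCCCCCCCCCC[Zn]CCCCCCCCCCCCCOC(C)=O
F5 | step 6 | 1-tert-butyl 4-methyl (2E)-2-[(1R)-14-acetoxy-1-hydroxytetradecyl]-3-methylbut-2-enedioate | COC(=O)/C(C)=C(\[C@H](O)CCCCCCCCCCCCCOC(C)=O)C(=O)OC(C)(C)C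
F6 | step 3 | tert-butyl 5-[(tert-butyldimethylsilyl)oxy]-4-methylfuran-3-carboxylate | CC1=C(O[Si](C)(C)C(C)(C)C)OC=C1C(=O)OC(C)(C)C
F7 | step 2 | tert-butyl 3-[(2-bromopropanoyl)oxy]-2-oxopropanoate (racemic) | CC(Br)C(=O)OCC(=O)C(=O)OC(C)(C)C
F8 | step 2 | tert-butyl 3-hydroxy-4-methyl-5-oxooxolane-3-carboxylate (racemic, diastereomer mixture) | CC1C(=O)OCC1(O)C(=O)OC(C)(C)C
F9 | step 2 | tert-butyl 3-[(chlorosulfinyl)oxy]-4-methyl-5-oxooxolane-3-carboxylate | CC1C(=O)OCC1(OS(=O)Cl)C(=O)OC(C)(C)C
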